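Count the protons before you trust any curve. That was the opening direction at this short meeting on one flask.

electrophile 0.10 M; protonated nucleophile 1.80 equiv; scavenger 0.800 equiv; time 10 h

    electrophile + nucleophile → acid set free + target (k1 = 6.4 M⁻¹ h⁻¹)
    nucleophile + acid set free ⇌ protonated nucleophile, settled at all times (K2 = 1900 M⁻¹)
    acid set free + free base ⇌ salt of the base, settled at all times (K3 = 49000 M⁻¹)
    electrophile + acid set free ⇌ idle adduct, settled at all times (K4 = 19 M⁻¹)
    acid set free + scavenger → scavenged by-product (k5 = 14 M⁻¹ h⁻¹)
    free base + target → over-reaction product (k6 = 0.84 M⁻¹ h⁻¹)

- acid set free is meant together with its idle adduct
- the amount of free base is what is sought; it is there from the start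
- what has gone from electrophile into another species counts as reacted, even if it can come back
- run time (flask): 10 h

- the equivalents of free base at which the part of the electrophile that has reacted at 10 h is just 90%

I spoke first. I said step 1 reaches the wanted part after 3.60 h with free nucleophile held at one equivalent of the electrophile charge. I named this the dose: free nucleophile, as a fraction of the electrophile charge, summed over time. Spread over the run, it asks for a mean of 0.360 of the electrophile charge as free nucleophile.

I then turned to the base. Because K3 stands 25.8 times above K2, I let the base take the protons. Each equivalent of base then frees one of nucleophile or takes up one of acid. With the scavenger left aside, free nucleophile is the base charged less twice the part reacted. So at 1.80 equivalents it reaches zero just at the wanted part, and that is my floor. At 2 equivalents the same balance gets there after 7.03 h, earlier than the run ends. I committed to a value between these two.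

The forecast's author put the need at 1.81 equiv, holding that the scavenger “gives back base late on”. That figure stood just above my floor, and I kept my range.

The flask needs 1.82 equiv, so the forecast holds within its margin. In this flask the half-life of electrophile by step 1 is 1.3 h at 0.838 h and 6.3 h at 10.0 h, longer at the end. Those half-lives read as free nucleophile of 0.827 and then 0.172 of the electrophile charge, the last below the mean of 0.360. A second flask has twice the free base, 3.64 equivalents. Reckoned with free nucleophile at 0.800 of the electrophile charge for the whole run, a pseudo-first-order decay, the dose gives 99.4% reacted; that flask's run reads 99.5%.

(The rate constants are those of an exercise.)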